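**Plan**

- Retrosynthesis: cut the C9 and C8 ester C–O bonds; then C2–C3 and C3–C4 (C3 is excised and ring B contracts to a cyclopentanone with C2 bonded to C4); then C5–CH3; then C5–C10, C4–C2 and C2–C1 (Pauson–Khand), which opens both rings to a 1,7-enyne; then C4–CH3, C5≡C4, C7–isopropenyl, C7=C6 and C10=C1, back to D-erythronolactone acetonide.
- Forward: the chain is built on the sugar dioxolane; one Pauson–Khand reaction closes ring A and a five-membered ring B; the angular methyl is added; ring B is enlarged to six members by inserting C3; enone reduction, acetonide removal and two acylations finish.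
- Enabling feature: in ring B the ketone carbon C2, the methylene C3 and the methyl-bearing C4 are contiguous, so C3 can be held back until a cis-hydrindanone carrying a C2=C4 silyl enol ether exists, and then inserted as a single carbon.
- Stereochemistry: C8/C9 from D-erythronolactone; C7 by 1,2-induction in a cuprate addition to a (Z)-enoate; C10 from the chair-like Pauson–Khand transition state; C5 from cis-selective cuprate addition; C4 from axial protonation in the Li/NH3 reduction; the side-chain centre from (R)-2-methylbutanoic acid.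

Key step: step 10

Remarks: eremophilane numbering is used (ring B = C1–C5, C10 with the ketone at C2; ring A = C5–C10); β is the face of the C5 methyl, α the face of the two oxygens. The C9 ester is read as the (E)-2-methylbut-2-enoate (tiglate) and the C8 ester as the (R)-2-methylbutanoate; (R)-2-methylbutanoic acid and tigloyl chloride are taken as purchasable single isomers.

**Route**

Step 1
Reactants: 1 2,3-O-isopropylidene-D-erythronolactone
Product: 2 2,3-O-isopropylidene-D-erythrofuranose (lactol; both anomers)
Conditions: DIBAL-H (1.1 equiv), CH2Cl2, −78 °C; Rochelle salt work-up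
Reagents that add atoms: none
Why: DIBAL-H reduction of a γ-lactone stops at the lactol because the tetrahedral aluminium alkoxide survives at −78 °C until work-up (lactone-to-lactol reduction); no stereocentre is touched.

Step 2
Reactants: 2 2,3-O-isopropylidene-D-erythrofuranose; 3 methyltriphenylphosphonium bromide
Product: 4 [(4R,5S)-2,2-dimethyl-5-vinyl-1,3-dioxolan-4-yl]methanol
Conditions: 3 (2.5 equiv), KOtBu (2.4 equiv), THF, 0 °C → rt
Reagents that add atoms: methyltriphenylphosphonium bromide 3 (as its ylide), C[P+](c1ccccc1)(c1ccccc1)c1ccccc1.[Br-]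
Why: Wittig methylenation of the lactol through its open hydroxy aldehyde; the lactone carbon becomes C10, the ylide carbon C1, and the two acetonide centres (C8, C9) are carried over unchanged.

Step 3
Reactants: 4 [(4R,5S)-2,2-dimethyl-5-vinyl-1,3-dioxolan-4-yl]methanol
Product: 5 (4S,5S)-2,2-dimethyl-5-vinyl-1,3-dioxolane-4-carbaldehyde
Conditions: Dess–Martin periodinane, CH2Cl2, 0 °C → rt; used at once
Reagents that add atoms: none
Why: Dess–Martin oxidation of the primary alcohol under non-basic conditions, chosen so that the cis-aldehyde, now epimerisable at C8, is not equilibrated to the trans isomer.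

Step 4
Reactants: 5 (4S,5S)-2,2-dimethyl-5-vinyl-1,3-dioxolane-4-carbaldehyde; 6 ethyl 2-(diphenoxyphosphoryl)acetate
Product: 7 ethyl (Z)-3-[(4R,5S)-2,2-dimethyl-5-vinyl-1,3-dioxolan-4-yl]prop-2-enoate
Conditions: 6, NaH, THF, −78 → −20 °C
Reagents that add atoms: ethyl 2-(diphenoxyphosphoryl)acetate 6, CCOC(=O)CP(=O)(Oc1ccccc1)Oc1ccccc1
Why: Ando variant of the Horner–Wadsworth–Emmons reaction: the diaryl phosphonate collapses under kinetic control at low temperature to the (Z)-enoate, and the weakly basic phosphonate anion leaves C8 untouched.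

Step 5
Reactants: 7 ethyl (Z)-3-[(4R,5S)-2,2-dimethyl-5-vinyl-1,3-dioxolan-4-yl]prop-2-enoate; 8 isopropenylmagnesium bromide
Product: 10 ethyl (3R)-3-[(4R,5S)-2,2-dimethyl-5-vinyl-1,3-dioxolan-4-yl]-4-methylpent-4-enoate, via silyl ketene acetal 9 (not isolated)
Conditions: 8 (2.5 equiv), CuBr·SMe2 (15 mol %), TMSCl (3 equiv), THF, −78 → −40 °C; aq NH4Cl
Reagents that add atoms: isopropenylmagnesium bromide 8, C=C(C)[Mg]Br
Why: Copper-catalysed, TMSCl-accelerated 1,4-addition of the Grignard reagent (cuprate conjugate addition): the (Z)-ester forces C8–H into the alkene plane (A1,3 strain), the face on the C9 side is covered by the cis vinyl group, and isopropenyl should therefore add from the O8 side to give the 7,8-syn (3R) ester, the sense known for (Z)-γ-alkoxy enoates; the silyl ketene acetal is hydrolysed on work-up.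

Step 6
Reactants: 10 ethyl (3R)-3-[(4R,5S)-2,2-dimethyl-5-vinyl-1,3-dioxolan-4-yl]-4-methylpent-4-enoate; 11 dimethyl (1-diazo-2-oxopropyl)phosphonate
Product: 13 (4R,5S)-2,2-dimethyl-4-[(3R)-2-methylhex-1-en-5-yn-3-yl]-5-vinyl-1,3-dioxolane, via aldehyde 12 (not isolated)
Conditions: DIBAL-H (1.05 equiv), CH2Cl2, −78 °C; then MeOH, K2CO3, 11, 0 °C → rt
Reagents that add atoms: dimethyl (1-diazo-2-oxopropyl)phosphonate 11, CC(=O)C(=[N+]=[N-])P(=O)(OC)OC
Why: DIBAL-H half-reduction of the ester to the aldehyde, followed in the same flask by Ohira–Bestmann (Seyferth–Gilbert) homologation, which adds C4 as the alkyne terminus; C7 is β to the aldehyde and cannot epimerise.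

Step 7
Reactants: 13 (4R,5S)-2,2-dimethyl-4-[(3R)-2-methylhex-1-en-5-yn-3-yl]-5-vinyl-1,3-dioxolane; 14 iodomethane
Product: 16 (4R,5S)-2,2-dimethyl-4-[(3R)-2-methylhept-1-en-5-yn-3-yl]-5-vinyl-1,3-dioxolane, via lithium acetylide 15 (not isolated)
Conditions: n-BuLi, THF, −78 °C; MeI, −78 → 0 °C
Reagents that add atoms: iodomethane 14, CI
Why: Deprotonation of the terminal alkyne and SN2 methylation of the lithium acetylide (acetylide alkylation) installs the future C4 methyl; nothing else in the molecule is acidic or electrophilic enough to interfere.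

Step 8
Reactants: 16 (4R,5S)-2,2-dimethyl-4-[(3R)-2-methylhept-1-en-5-yn-3-yl]-5-vinyl-1,3-dioxolane; 17 dicobalt octacarbonyl
Product: 19 Pauson–Khand enone (cyclopentenone C1H2–C2(=O)–C4(CH3)=C5 fused through C5–C10 to ring A; 7β-isopropenyl; 8α,9α-acetonide; 10β-H), via alkyne hexacarbonyldicobalt complex 18 (not isolated)
Conditions: Co2(CO)8 (1.1 equiv), CH2Cl2, rt; then NMO·H2O (6 equiv), 0 °C → rt
Reagents that add atoms: dicobalt octacarbonyl 17 (source of the C2 carbonyl), O=C=[Co](=C=O)(=C=O)(=C=O)[Co](=C=O)(=C=O)(=C=O)=C=O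
Why: Amine-N-oxide-promoted intramolecular Pauson–Khand [2+2+1] cycloaddition of the 1,7-enyne forms C5–C10, C4–C2 and C2–C1; the cobaltacycle needs C1 equatorial on the forming ring A, so the chair with isopropenyl and O8 equatorial (O9 axial) should set H10 trans to O9, and the isopropenyl group cannot take part because it would close a four-membered ring.

Step 9
Reactants: 19 Pauson–Khand enone; 20 methyllithium
Product: 21 cis-hydrindanone trimethylsilyl enol ether (C2(OSiMe3)=C4(CH3); 5β-CH3; 10β-H; 7β-isopropenyl; 8α,9α-acetonide)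
Conditions: Me2CuLi (from MeLi and CuI, 3 equiv), TMSCl (5 equiv), Et3N, THF, −78 → −20 °C; cold NaHCO3 work-up, filtration through basic alumina
Reagents that add atoms: methyllithium 20 (delivered as lithium dimethylcuprate), [Li]C; chlorotrimethylsilane, C[Si](C)(C)Cl
Why: TMSCl-accelerated Gilman conjugate addition with in situ O-silylation of the enolate; methyl should add to C5 from the face of H10, away from the axial C9–O bond and the C9 ring residue, giving the cis ring fusion, and the enolate is trapped regiospecifically as the C2=C4 silyl enol ether.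

Step 10
Reactants: 21 cis-hydrindanone trimethylsilyl enol ether; 22 diiodomethane
Product: 25 cis-octal-3-en-2-one (C2=O; C3=C4; 4-CH3; 5β-CH3; 10β-H; 7β-isopropenyl; 8α,9α-acetonide), via siloxycyclopropane 23 (not isolated), via beta-chloro ketone 24 (not isolated)
Conditions: Et2Zn, CH2I2, toluene, 0 °C → rt, pyridine quench; FeCl3, pyridine, DMF, 0 °C → rt; NaOAc, MeOH, 65 °C (crude material carried through)
Reagents that add atoms: diiodomethane 22 (as EtZnCH2I), ICI
Why: The Furukawa carbenoid EtZnCH2I transfers its methylene to the electron-rich C2=C4 bond in a concerted Simmons–Smith step, giving siloxycyclopropane 23 in which the new carbon C3 is bonded to both C2 and C4. Iron(III) chloride then oxidises the cyclopropyl silyl ether by one electron to an oxygen-centred radical with loss of silicon, β-scission breaks the internal C2–C4 bond to give the C2 ketone and a tertiary C4 radical, this radical takes chlorine from a second FeCl3 to give 24, and sodium acetate removes HCl to the conjugated C3=C4 enone. The closest known reaction type is the Ito–Saegusa one-carbon homologation of cycloalkanone silyl enol ethers to 2-cycloalkenones. The three-membered ring closes by a [2+1] methylene transfer, and the six-membered ring B arises not by a cyclisation but by cleavage of the zero-atom bridge of the bicyclo[3.1.0]hexane, which leaves C3 inserted between C2 and C4. No stereocentre is created in the end, since the cyclopropane carbons and the chlorinated C4 are transient and finish as sp2 carbons, so the face of methylene transfer is irrelevant and C5, C7, C8, C9 and C10 are untouched. The step needs insertion between C2 and C4 rather than C1 and C2, which the enol ether position left by the conjugate methylation fixes; it needs attack on the enol ether in preference to the isopropenyl group, which the higher nucleophilicity of the silyl enol ether and a limited charge of carbenoid should secure; and it needs internal rather than external cyclopropane cleavage, which the tertiary radical and the relief of strain favour, while pyridine-buffered FeCl3 in DMF should spare the acetonide.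

Step 11
Reactants: 25 cis-octal-3-en-2-one
Product: 27 cis-decalin-2-one (4β-CH3; 5β-CH3; 10β-H; 7β-isopropenyl; 8α,9α-acetonide), via lithium enolate 26 (not isolated)
Conditions: Li, NH3(l)/THF, t-BuOH (1 equiv), −78 °C; isoprene, then solid NH4Cl
Reagents that add atoms: none
Why: Dissolving-metal (Birch-type) reduction of the enone: the β-carbanion at C4 is protonated axially on ring B in the conformer that keeps isopropenyl and O8 equatorial, which should put the C4 methyl equatorial and cis to the C5 methyl (the more stable epimer), and the enolate is protonated on quenching; isolated alkenes and the acetonide are inert.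

Step 12
Reactants: 27 cis-decalin-2-one acetonide
Product: 28 8α,9α-dihydroxy cis-decalin-2-one (4β,5β-dimethyl; 10β-H; 7β-isopropenyl)
Conditions: AcOH/H2O (4:1), 45 °C
Reagents that add atoms: none
Why: Acid-catalysed hydrolysis of the cis-fused dioxolane (acetal cleavage); dilute acetic acid is too weak to protonate the isopropenyl group and leaves the ketone alone.

Step 13
Reactants: 28 8α,9α-dihydroxy cis-decalin-2-one; 29 (R)-2-methylbutanoic acid
Product: 31 8-O-[(R)-2-methylbutanoyl] 9α-hydroxy cis-decalin-2-one, via O-acylisourea 30 (not isolated)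
Conditions: 29 (1.1 equiv), DCC (1.1 equiv), DMAP (0.1 equiv), CH2Cl2, −20 → 0 °C
Reagents that add atoms: (R)-2-methylbutanoic acid 29, CC[C@@H](C)C(=O)O
Why: Steglich esterification at low temperature should acylate the equatorial C8 hydroxyl selectively because the axial C9 hydroxyl is syn-axial to the C5–C4 bond and flanked by the ring fusion; a simple α-branched alkanoic acid does not racemise under these conditions.

Step 14
Reactants: 31 8-O-[(R)-2-methylbutanoyl] 9α-hydroxy cis-decalin-2-one; 32 tigloyl chloride
Product: 33 CNP0312791.1 (8α-O-(R)-2-methylbutanoyl; 9α-O-tigloyl; 4β,5β-dimethyl; 10β-H; 7β-isopropenyl cis-decalin-2-one)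
Conditions: 32 (3 equiv), DMAP (1 equiv), pyridine, toluene, 60 °C
Reagents that add atoms: tigloyl chloride 32, C/C=C(\C)C(=O)Cl
Why: DMAP-catalysed acylation with the acid chloride under forcing conditions esterifies the remaining hindered axial alcohol; the (E)-tiglate is the stable geometric isomer, and pyridine in place of a trialkylamine avoids vinylketene formation and deconjugation.

**Compound list**

1 | 2,3-O-isopropylidene-D-erythronolactone | CC1(C)O[C@@H]2COC(=O)[C@@H]2O1 | starting material
2 | 2,3-O-isopropylidene-D-erythrofuranose (lactol, both anomers) | CC1(C)O[C@@H]2COC(O)[C@@H]2O1 | intermediate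
3 | methyltriphenylphosphonium bromide | C[P+](c1ccccc1)(c1ccccc1)c1ccccc1.[Br-] | starting material
4 | [(4R,5S)-2,2-dimethyl-5-vinyl-1,3-dioxolan-4-yl]methanol | CC1(C)O[C@H](CO)[C@H](C=C)O1 | intermediate
5 | (4S,5S)-2,2-dimethyl-5-vinyl-1,3-dioxolane-4-carbaldehyde | CC1(C)O[C@H](C=O)[C@H](C=C)O1 | intermediate
6 | ethyl 2-(diphenoxyphosphoryl)acetate | CCOC(=O)CP(=O)(Oc1ccccc1)Oc1ccccc1 | starting material
7 | ethyl (Z)-3-[(4R,5S)-2,2-dimethyl-5-vinyl-1,3-dioxolan-4-yl]prop-2-enoate | CC1(C)O[C@H](/C=C\C(=O)OCC)[C@H](C=C)O1 | intermediate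
8 | isopropenylmagnesium bromide | C=C(C)[Mg]Br | starting material
9 | ethyl trimethylsilyl ketene acetal of ester 10 | CCOC(O[Si](C)(C)C)=C[C@H](C(C)=C)[C@H]1OC(C)(C)O[C@H]1C=C | intermediate
10 | ethyl (3R)-3-[(4R,5S)-2,2-dimethyl-5-vinyl-1,3-dioxolan-4-yl]-4-methylpent-4-enoate | CCOC(=O)C[C@H](C(C)=C)[C@H]1OC(C)(C)O[C@H]1C=C | intermediate
11 | dimethyl (1-diazo-2-oxopropyl)phosphonate | CC(=O)C(=[N+]=[N-])P(=O)(OC)OC | starting material
12 | (3R)-3-[(4R,5S)-2,2-dimethyl-5-vinyl-1,3-dioxolan-4-yl]-4-methylpent-4-enal | O=CC[C@H](C(C)=C)[C@H]1OC(C)(C)O[C@H]1C=C | intermediate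
13 | (4R,5S)-2,2-dimethyl-4-[(3R)-2-methylhex-1-en-5-yn-3-yl]-5-vinyl-1,3-dioxolane | C#CC[C@H](C(C)=C)[C@H]1OC(C)(C)O[C@H]1C=C | intermediate
14 | iodomethane | CI | starting material
15 | lithium acetylide of 13 | [Li]C#CC[C@H](C(C)=C)[C@H]1OC(C)(C)O[C@H]1C=C | intermediate
16 | (4R,5S)-2,2-dimethyl-4-[(3R)-2-methylhept-1-en-5-yn-3-yl]-5-vinyl-1,3-dioxolane | CC#CC[C@H](C(C)=C)[C@H]1OC(C)(C)O[C@H]1C=C | intermediate
17 | dicobalt octacarbonyl | O=C=[Co](=C=O)(=C=O)(=C=O)[Co](=C=O)(=C=O)(=C=O)=C=O | starting material
18 | hexacarbonyldicobalt complex of the alkyne of 16 | CC12[Co]3(=C=O)(=C=O)(=C=O)[Co]1(=C=O)(=C=O)(=C=O)C23C[C@H](C(C)=C)[C@H]1OC(C)(C)O[C@H]1C=C | intermediate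
19 | Pauson–Khand enone: C2 ketone, C4(CH3)=C5, 7β-isopropenyl, 8α,9α-acetonide, 10β-H | C=C(C)[C@H]1CC2=C(C)C(=O)C[C@@H]2[C@@H]3OC(C)(C)O[C@H]13 | intermediate
20 | methyllithium | [Li]C | starting material
21 | cis-hydrindanone trimethylsilyl enol ether: C2(OSiMe3)=C4(CH3), 5β-CH3, 10β-H, 7β-isopropenyl, 8α,9α-acetonide | C=C(C)[C@H]1C[C@@]2(C)[C@H](CC(O[Si](C)(C)C)=C2C)[C@@H]3OC(C)(C)O[C@H]13 | intermediate (key-step precursor)
22 | diiodomethane | ICI | starting material
23 | siloxycyclopropane: C3 bridging C2(OSiMe3) and C4(CH3), either face | C=C(C)[C@H]1C[C@@]2(C)[C@H](CC3(O[Si](C)(C)C)CC23C)[C@@H]4OC(C)(C)O[C@H]14 | intermediate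
24 | 4-chloro-4-methyl cis-decalin-2-one, either C4 epimer | C=C(C)[C@H]1C[C@@]2(C)[C@H](CC(=O)CC2(C)Cl)[C@@H]3OC(C)(C)O[C@H]13 | intermediate
25 | cis-octal-3-en-2-one: 4-CH3, 5β-CH3, 10β-H, 7β-isopropenyl, 8α,9α-acetonide | C=C(C)[C@H]1C[C@@]2(C)[C@H](CC(=O)C=C2C)[C@@H]3OC(C)(C)O[C@H]13 | intermediate (key-step product)
26 | lithium C2=C3 enolate of 27 | C=C(C)[C@H]1C[C@@]2(C)[C@H](CC(O[Li])=C[C@@H]2C)[C@@H]3OC(C)(C)O[C@H]13 | intermediate
27 | cis-decalin-2-one: 4β,5β-dimethyl, 10β-H, 7β-isopropenyl, 8α,9α-acetonide | C=C(C)[C@H]1C[C@@]2(C)[C@H](CC(=O)C[C@@H]2C)[C@@H]3OC(C)(C)O[C@H]13 | intermediate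
28 | 8α,9α-dihydroxy cis-decalin-2-one: 4β,5β-dimethyl, 10β-H, 7β-isopropenyl | C=C(C)[C@H]1C[C@@]2(C)[C@H](CC(=O)C[C@@H]2C)[C@H](O)[C@@H]1O | intermediate
29 | (R)-2-methylbutanoic acid | CC[C@@H](C)C(=O)O | starting material
30 | O-[(R)-2-methylbutanoyl]-N,N'-dicyclohexylisourea | CC[C@@H](C)C(=O)OC(=NC1CCCCC1)NC1CCCCC1 | intermediate
31 | 8-O-[(R)-2-methylbutanoyl] 9α-hydroxy cis-decalin-2-one | C=C(C)[C@H]1C[C@@]2(C)[C@H](CC(=O)C[C@@H]2C)[C@H](O)[C@@H]1OC(=O)[C@H](C)CC | intermediate
32 | tigloyl chloride, (E)-2-methylbut-2-enoyl chloride | C/C=C(\C)C(=O)Cl | starting material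
33 | CNP0312791.1 | C=C(C)[C@H]1C[C@@]2(C)[C@H](CC(=O)C[C@@H]2C)[C@H](OC(=O)/C(C)=C/C)[C@@H]1OC(=O)[C@H](C)CC | target

**Count and risks**

Total steps: 14. Longest linear sequence: 14 steps (1 → 33).

The three steps most likely to fail are these.

Step 9. The cuprate may not add to the fully substituted β-carbon C5 of the α-methylated enone, so that recovery of enone, 1,2-addition or reduction compete and no regiochemically pure enol ether is obtained. The fallback sets out from the terminal alkyne 13 and comes back at enone 25; it postpones the C4 methyl so that C5 is built on a less hindered enone. Pauson–Khand cyclisation of 13 under the conditions of step 8 passes through the alkyne–cobalt complex F1 and gives the α-unsubstituted hydrindenone F2. This β,β-disubstituted enone should take Me2CuLi/TMSCl readily and give the C5-methylated silyl enol ether F3. The ring expansion of step 10 (Et2Zn/CH2I2, then FeCl3, then NaOAc) runs through the siloxycyclopropane F4 and the β-chloro ketone F5 to the enone lacking the C4 methyl F6. A second Me2CuLi/TMSCl addition, now at C4, gives the silyl enol ether F7, and Saegusa–Ito dehydrogenation (Pd(OAc)2, MeCN) restores the C3=C4 double bond with its methyl in place, which is 25.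

Step 10. Methylene transfer to the hindered tetrasubstituted enol ether may be slow, which would let desilylation by zinc iodide or cyclopropanation of the isopropenyl group compete, and iron(III) may loosen the acetonide during the opening. The fallback sets out from 21 and comes back at 25; it replaces the zinc carbenoid and the radical opening by a free dihalocarbene and an ionic opening. Dibromocarbene (CHBr3, KOtBu, pentane, −20 °C) is small and strongly electrophilic and should add to the enol ether to give the dibromo siloxycyclopropane F8. On warming this opens by the cyclopropyl-to-allyl cation pathway with loss of the silyl group to the 3-bromo enone F9. Radical hydrodebromination (Bu3SnH, AIBN, benzene, 80 °C) then gives 25.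

Step 5. Facial selectivity at C7 may be poor, or the (Z)-enoate may isomerise before the copper reagent adds.

Further compounds
F1 | step 9 | hexacarbonyldicobalt complex of terminal alkyne 13 | C12[Co]3(=C=O)(=C=O)(=C=O)[Co]1(=C=O)(=C=O)(=C=O)C23C[C@H](C(C)=C)[C@H]1OC(C)(C)O[C@H]1C=C
F2 | step 9 | Pauson–Khand enone without the C4 methyl (C4H=C5) | C=C(C)[C@H]1CC2=CC(=O)C[C@@H]2[C@@H]3OC(C)(C)O[C@H]13
F3 | step 9 | cis-hydrindanone trimethylsilyl enol ether without the C4 methyl | C=C(C)[C@H]1C[C@@]2(C)[C@H](CC(O[Si](C)(C)C)=C2)[C@@H]3OC(C)(C)O[C@H]13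
F4 | step 9 | siloxycyclopropane without the C4 methyl | C=C(C)[C@H]1C[C@@]2(C)[C@H](CC3(O[Si](C)(C)C)CC23)[C@@H]4OC(C)(C)O[C@H]14
F5 | step 9 | 4-chloro cis-decalin-2-one without the C4 methyl | C=C(C)[C@H]1C[C@@]2(C)[C@H](CC(=O)CC2Cl)[C@@H]3OC(C)(C)O[C@H]13
F6 | step 9 | cis-octal-3-en-2-one without the C4 methyl | C=C(C)[C@H]1C[C@@]2(C)[C@H](CC(=O)C=C2)[C@@H]3OC(C)(C)O[C@H]13
F7 | step 9 | C2=C3 trimethylsilyl enol ether with the C4 methyl added | C=C(C)[C@H]1C[C@@]2(C)[C@H](CC(O[Si](C)(C)C)=CC2C)[C@@H]3OC(C)(C)O[C@H]13
F8 | step 10 | 3,3-dibromo siloxycyclopropane from 21 | C=C(C)[C@H]1C[C@@]2(C)[C@H](CC3(O[Si](C)(C)C)C(Br)(Br)C23C)[C@@H]4OC(C)(C)O[C@H]14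
F9 | step 10 | 3-bromo cis-octal-3-en-2-one | C=C(C)[C@H]1C[C@@]2(C)[C@H](CC(=O)C(Br)=C2C)[C@@H]3OC(C)(C)O[C@H]13
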